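**Plan**

1. Retrosynthesis: the C-3''–OH of the pyranol ring D is traced back to a C-3''/C-4'' epoxide and then to a 2,2-dimethyl-2H-chromene. Ring D is cut at C-3'–C-4'' and at O(4')–C-2'', which leaves a flavan with a free 4'-OH and prenal. Further cuts: O-1–C-2 (Mitsunobu), C-3–C-4 (Claisen–Schmidt), C-2'–prenyl (aryl–metal allylation), C-6–C(CH3)2CH=CH2 (aromatic Claisen).
2. Forward: an A-ring aldehyde and a B-ring methyl ketone are joined to a chalcone, the enone is reduced in two stages, ring C is closed, and ring D is annulated last on the complete flavan and then taken to the alcohol.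
3. Enabling feature: on ring B the phenolic oxygen on C-4' sits beside an unsubstituted C-3'–H, while its other ortho carbon C-5' carries oxygen. This O–C-4'=C-3'–H unit is a 1,3-O,C-bisnucleophile that takes up the C5 enal as a 2,2-dimethyl-2H-pyran in one operation. The C-3''=C-4'' bond so formed is the only cis, aryl-conjugated alkene in the molecule, so it can be oxidised apart from the prenyl and 1,1-dimethylallyl groups.
4. Stereochemistry: C-2 (S) from CBS reduction to the (R)-carbinol and inversion in the Mitsunobu closure; C-3'' (S) from (S,S)-Mn(salen) epoxidation and hydride opening at benzylic C-4''.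
5. Protecting groups: SEM on the A-ring oxygen that becomes O-1 (fluoride), allyl on O-4' (Pd(0)), MOM on O-7 and O-5' (acid, last step).

Key step: step 16

Remark: flavan numbering is used (rings A/C: O-1, C-2 to C-8a; ring B: C-1' to C-6'); ring D is numbered O-1'', C-2'' (gem-dimethyl), C-3'' (carbinol), C-4'' (benzylic); the target is (2S,3''S).
Remark: 2-bromo-4,5-dihydroxybenzaldehyde is taken as a catalogue compound.
Remark: the (S,S)-Mn(salen) catalyst is assumed to attack this chromene with the facial sense usual for 2,2-dimethyl-2H-chromenes, which corresponds to the (3''S,4''S)-epoxide; should the opposite sense be found, the (R,R)-catalyst is used.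

**Route**

Step 1
Reactants: 1 2,4-dihydroxybenzaldehyde
Product: 2 2-hydroxy-4-[(3-methylbut-2-en-1-yl)oxy]benzaldehyde
Conditions: prenyl bromide (1.05 eq), K2CO3 (1.1 eq), acetone, rt
Reagents that add atoms: prenyl bromide CC(C)=CCBr
Why: Williamson etherification; the 2-OH is held in a hydrogen bond to the formyl group and is the weaker acid and nucleophile, so mono-alkylation should take place at the 4-OH.

Step 2
Reactants: 2 2-hydroxy-4-[(3-methylbut-2-en-1-yl)oxy]benzaldehyde
Product: 3 4-[(3-methylbut-2-en-1-yl)oxy]-2-{[2-(trimethylsilyl)ethoxy]methoxy}benzaldehyde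
Conditions: SEMCl, K2CO3, DMF, 50 °C
Reagents that add atoms: 2-(trimethylsilyl)ethoxymethyl chloride C[Si](C)(C)CCOCCl
Why: Williamson-type alkylation of the chelated phenol under more forcing conditions; an O-alkyl group at C-2 removes the hydrogen-bond bias toward C-3 in the next step, and SEM is inert to heat, base and hydride and is cleaved later by fluoride.

Step 3
Reactants: 3 4-[(3-methylbut-2-en-1-yl)oxy]-2-{[2-(trimethylsilyl)ethoxy]methoxy}benzaldehyde
Product: 5 4-hydroxy-5-(2-methylbut-3-en-2-yl)-2-{[2-(trimethylsilyl)ethoxy]methoxy}benzaldehyde, via ortho-dienone 4 (not isolated)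
Conditions: EtOH–H2O (4:1), 130 °C, sealed tube
Reagents that add atoms: none
Why: Aromatic Claisen rearrangement: the [3,3] shift of the prenyl ether inverts the allyl unit and so delivers the 1,1-dimethylallyl group to an ortho carbon, C-5 being expected over C-3 because C-3 lies between two alkoxy groups and would have to take up a tertiary carbon (the outcome known for closely related 2-alkoxy-4-prenyloxybenzaldehydes); enolisation of dienone 4 gives the phenol.

Step 4
Reactants: 5 4-hydroxy-5-(2-methylbut-3-en-2-yl)-2-{[2-(trimethylsilyl)ethoxy]methoxy}benzaldehyde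
Product: 6 4-(methoxymethoxy)-5-(2-methylbut-3-en-2-yl)-2-{[2-(trimethylsilyl)ethoxy]methoxy}benzaldehyde
Conditions: MOMCl, K2CO3, DMF, 0 °C → rt
Reagents that add atoms: chloromethyl methyl ether COCCl
Why: O-alkylation of the acidic para-formyl phenoxide (MOM protection); the small electrophile should tolerate the neighbouring tertiary alkyl group, and the phenol must be masked for the base-mediated condensation and for the later annulation and oxidation.

Step 5
Reactants: 7 2-bromo-4,5-dihydroxybenzaldehyde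
Product: 8 4-(allyloxy)-2-bromo-5-hydroxybenzaldehyde
Conditions: allyl bromide (1.0 eq), K2CO3 (1.0 eq), DMF, 0 °C → rt
Reagents that add atoms: allyl bromide C=CCBr
Why: Williamson etherification; the 4-OH is para to the formyl group and therefore the more acidic phenol, so one equivalent of base should generate and alkylate the 4-phenoxide selectively.

Step 6
Reactants: 8 4-(allyloxy)-2-bromo-5-hydroxybenzaldehyde
Product: 9 4-(allyloxy)-2-bromo-5-(methoxymethoxy)benzaldehyde
Conditions: MOMCl, K2CO3, DMF, rt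
Reagents that add atoms: chloromethyl methyl ether COCCl
Why: MOM protection of the remaining phenol by O-alkylation; this fixes the difference between O-4' (allyl, removed before the key step) and O-5' (MOM, kept to the end).

Step 7
Reactants: 9 4-(allyloxy)-2-bromo-5-(methoxymethoxy)benzaldehyde
Product: 10 1-[4-(allyloxy)-2-bromo-5-(methoxymethoxy)phenyl]ethan-1-ol (racemic)
Conditions: MeMgBr, THF, −78 → 0 °C
Reagents that add atoms: methylmagnesium bromide C[Mg]Br
Why: Grignard addition to the aldehyde; the new carbinol centre is racemic and is removed by oxidation in step 9, and the alcohol masks the carbonyl carbon during the metalation of step 8.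

Step 8
Reactants: 10 1-[4-(allyloxy)-2-bromo-5-(methoxymethoxy)phenyl]ethan-1-ol (racemic)
Product: 12 1-[4-(allyloxy)-5-(methoxymethoxy)-2-(3-methylbut-2-en-1-yl)phenyl]ethan-1-ol (racemic), via dilithio alkoxide 11 (not isolated)
Conditions: n-BuLi (2.2 eq), THF, −78 °C; CuBr·SMe2 (10 mol%), prenyl bromide, −78 → 0 °C
Reagents that add atoms: prenyl bromide CC(C)=CCBr
Why: Deprotonation of the alcohol and bromine–lithium exchange (far faster at −78 °C than any attack on the allyl ether) give aryllithium 11, which under copper catalysis is alkylated by prenyl bromide at its primary carbon (SN2-type allylic substitution, since attack at the γ-carbon would create a quaternary centre).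

Step 9
Reactants: 12 1-[4-(allyloxy)-5-(methoxymethoxy)-2-(3-methylbut-2-en-1-yl)phenyl]ethan-1-ol (racemic)
Product: 13 1-[4-(allyloxy)-5-(methoxymethoxy)-2-(3-methylbut-2-en-1-yl)phenyl]ethan-1-one
Conditions: Dess–Martin periodinane, CH2Cl2, 0 °C → rt
Reagents that add atoms: none
Why: Dess–Martin oxidation of the benzylic secondary alcohol to the methyl ketone under neutral conditions that leave the alkenes and acetal-type ethers untouched.

Step 10
Reactants: 13 1-[4-(allyloxy)-5-(methoxymethoxy)-2-(3-methylbut-2-en-1-yl)phenyl]ethan-1-one; 6 4-(methoxymethoxy)-5-(2-methylbut-3-en-2-yl)-2-{[2-(trimethylsilyl)ethoxy]methoxy}benzaldehyde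
Product: 14 (E)-1-[4-(allyloxy)-5-(methoxymethoxy)-2-(3-methylbut-2-en-1-yl)phenyl]-3-[4-(methoxymethoxy)-5-(2-methylbut-3-en-2-yl)-2-{[2-(trimethylsilyl)ethoxy]methoxy}phenyl]prop-2-en-1-one
Conditions: KOH, EtOH–H2O, rt
Reagents that add atoms: none
Why: Claisen–Schmidt condensation (aldol addition and E1cB dehydration) forms the bond that becomes C-3–C-4 and should give the (E)-enone; allyl, MOM and SEM ethers are stable to hydroxide.

Step 11
Reactants: 14 the (E)-chalcone of step 10
Product: 15 1-[4-(allyloxy)-5-(methoxymethoxy)-2-(3-methylbut-2-en-1-yl)phenyl]-3-[4-(methoxymethoxy)-5-(2-methylbut-3-en-2-yl)-2-{[2-(trimethylsilyl)ethoxy]methoxy}phenyl]propan-1-one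
Conditions: Cu(OAc)2·H2O (5 mol%), 1,2-bis(diphenylphosphino)benzene (5 mol%), (EtO)2MeSiH, t-BuOH, toluene, rt
Reagents that add atoms: none
Why: Copper hydride-catalysed conjugate reduction (Stryker-type): the phosphine-ligated Cu–H adds 1,4 to the enone only and t-BuOH protonates the copper enolate, so the prenyl, 1,1-dimethylallyl and allyl alkenes should remain.

Step 12
Reactants: 15 the saturated ketone of step 11
Product: 16 (1R)-1-[4-(allyloxy)-5-(methoxymethoxy)-2-(3-methylbut-2-en-1-yl)phenyl]-3-[4-(methoxymethoxy)-5-(2-methylbut-3-en-2-yl)-2-{[2-(trimethylsilyl)ethoxy]methoxy}phenyl]propan-1-ol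
Conditions: (S)-2-methyl-CBS-oxazaborolidine (20 mol%), catecholborane, toluene, −78 → −40 °C; aqueous NaOH work-up
Reagents that add atoms: none
Why: Corey–Bakshi–Shibata reduction: the (S)-oxazaborolidine binds the ketone with the aryl group as the large substituent and should give the (R)-carbinol; catecholborane at low temperature does not hydroborate the isolated alkenes.

Step 13
Reactants: 16 the (1R)-carbinol of step 12
Product: 17 (1R)-1-[4-(allyloxy)-5-(methoxymethoxy)-2-(3-methylbut-2-en-1-yl)phenyl]-3-[2-hydroxy-4-(methoxymethoxy)-5-(2-methylbut-3-en-2-yl)phenyl]propan-1-ol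
Conditions: TBAF, THF–DMPU, 50–60 °C
Reagents that add atoms: none
Why: Fluoride-induced SEM cleavage: fluoride attacks silicon and the hemiformal left behind collapses, which frees only the A-ring phenol; MOM and allyl ethers and the carbinol centre (no para-hydroxy group on ring B) are not affected.

Step 14
Reactants: 17 the (1R)-phenol carbinol of step 13
Product: 18 (2S)-2-[4-(allyloxy)-5-(methoxymethoxy)-2-(3-methylbut-2-en-1-yl)phenyl]-7-(methoxymethoxy)-6-(2-methylbut-3-en-2-yl)chromane
Conditions: PPh3, DIAD, toluene, 0 °C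
Reagents that add atoms: none
Why: Intramolecular Mitsunobu etherification: the oxyphosphonium of the secondary alcohol is displaced by the neighbouring phenoxide in an SN2 6-exo-tet closure with inversion, (R)-carbinol to (2S)-flavan; O-4' is alkylated so that no para-quinone methide can form, and low temperature in a non-polar solvent is used to hold back ionisation.

Step 15
Reactants: 18 the (2S)-flavan allyl ether of step 14
Product: 19 2-(methoxymethoxy)-4-[(2S)-7-(methoxymethoxy)-6-(2-methylbut-3-en-2-yl)chroman-2-yl]-5-(3-methylbut-2-en-1-yl)phenol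
Conditions: Pd(PPh3)4 (5 mol%), morpholine, THF, rt
Reagents that add atoms: none
Why: Palladium(0)-catalysed deallylation (Tsuji–Trost type): only the aryl allyl ether can ionise to a π-allyl complex, which morpholine intercepts, and the neutral room-temperature conditions give the 4'-hydroxyflavan no opportunity for ring opening.

Step 16
Reactants: 19 2-(methoxymethoxy)-4-[(2S)-7-(methoxymethoxy)-6-(2-methylbut-3-en-2-yl)chroman-2-yl]-5-(3-methylbut-2-en-1-yl)phenol; 20 3-methylbut-2-enal (prenal)
Product: 23 (2S)-7-(methoxymethoxy)-2-[8-(methoxymethoxy)-2,2-dimethyl-5-(3-methylbut-2-en-1-yl)-2H-chromen-6-yl]-6-(2-methylbut-3-en-2-yl)chromane, via benzodioxaborin 21 (not isolated), via ortho-quinone methide 22 (not isolated)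
Conditions: PhB(OH)2 (1.1 eq), AcOH (cat.), toluene, reflux, Dean–Stark
Reagents that add atoms: none
Why: Phenol 19, PhB(OH)2 and prenal condense to a boron-bridged assembly in which the unsubstituted ortho carbon C-3' attacks the aldehyde carbon intramolecularly, which forms the C-3'–C-4'' bond and gives benzodioxaborin 21; acid-assisted cycloreversion of 21 releases the boronic acid and ortho-quinone methide 22. The 1-oxatriene of 22 (O-4'=C-4'–C-3'=C-4''–C-3''=C-2'') then closes thermally to form the O-4'–C-2'' bond and restore the aromatic ring B. The closest known reaction type is the phenylboronic acid-mediated chromenylation of phenols with α,β-unsaturated aldehydes (formal [3+3] annulation, ortho-hydroxyalkylation followed by oxa-6π electrocyclisation). The one ring that closes, the 2H-pyran ring D, does so by disrotatory 6π electrocyclisation after the intermolecular C–C bond formation. No stereocentre is created, since the carbinol carbon of 21 becomes sp2 in 22 and C-2 of the flavan is a spectator that is not in a vinylogously acidic position of 22. The step needs site selectivity among the oxygenated arene positions, and this is secured because O-4' is the only free phenol (O-5' and O-7 carry MOM groups, so no boron template can form there and C-6' and C-8 are not attacked) and because its second ortho carbon, C-5', is blocked by oxygen.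

Step 17
Reactants: 23 the 2H-chromene of step 16
Product: 24 (2S)-2-[(3S,4S)-3,4-epoxy-8-(methoxymethoxy)-2,2-dimethyl-5-(3-methylbut-2-en-1-yl)chroman-6-yl]-7-(methoxymethoxy)-6-(2-methylbut-3-en-2-yl)chromane
Conditions: (S,S)-Jacobsen Mn(salen)Cl (5 mol%), 4-phenylpyridine N-oxide (0.2 eq), aq. NaOCl (pH 11.3), CH2Cl2, 0 °C
Reagents that add atoms: sodium hypochlorite [Na+].[O-]Cl
Why: Jacobsen–Katsuki epoxidation: the Mn(V)-oxo salen species transfers oxygen to the cis, aryl-conjugated C-3''=C-4'' bond with the face set by the (S,S)-ligand ((3''S,4''S)-epoxide expected); the isolated trisubstituted prenyl alkene and the hindered 1,1-dimethylallyl alkene are poor substrates for this catalyst and both phenols are masked.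

Step 18
Reactants: 24 the (3''S,4''S)-epoxide of step 17
Product: 25 (3S)-8-(methoxymethoxy)-6-[(2S)-7-(methoxymethoxy)-6-(2-methylbut-3-en-2-yl)chroman-2-yl]-2,2-dimethyl-5-(3-methylbut-2-en-1-yl)chroman-3-ol
Conditions: LiAlH4, THF, 0 °C → rt
Reagents that add atoms: none
Why: Reductive epoxide opening: hydride attacks the benzylic, less hindered C-4'' in an SN2 process, while C-3'' is shielded by the adjacent gem-dimethyl carbon, so the C-3''–O bond and its (S) configuration are kept.

Step 19
Reactants: 25 the bis-MOM ether of step 18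
Product: 26 (3S)-6-[(2S)-7-hydroxy-6-(2-methylbut-3-en-2-yl)chroman-2-yl]-2,2-dimethyl-5-(3-methylbut-2-en-1-yl)chromane-3,8-diol
Conditions: HCl (dilute, in MeOH), 0 °C → rt
Reagents that add atoms: none
Why: Acid-catalysed acetal exchange with methanol removes both phenolic MOM groups (MOM deprotection); dilute acid at low temperature is chosen to spare the prenyl and 1,1-dimethylallyl alkenes, the tertiary alkyl aryl ether and the benzylic ether of the flavan.

**Compound list**

1 | 2,4-dihydroxybenzaldehyde | O=Cc1ccc(O)cc1O | starting material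
2 | 2-hydroxy-4-[(3-methylbut-2-en-1-yl)oxy]benzaldehyde | O=Cc1ccc(OCC=C(C)C)cc1O | intermediate
3 | 4-[(3-methylbut-2-en-1-yl)oxy]-2-{[2-(trimethylsilyl)ethoxy]methoxy}benzaldehyde | O=Cc1ccc(OCC=C(C)C)cc1OCOCC[Si](C)(C)C | intermediate
4 | 4-formyl-6-(2-methylbut-3-en-2-yl)-3-{[2-(trimethylsilyl)ethoxy]methoxy}cyclohexa-2,4-dien-1-one (racemic, not isolated) | O=CC1=CC(C(C)(C)C=C)C(=O)C=C1OCOCC[Si](C)(C)C | intermediate
5 | 4-hydroxy-5-(2-methylbut-3-en-2-yl)-2-{[2-(trimethylsilyl)ethoxy]methoxy}benzaldehyde | O=Cc1cc(C(C)(C)C=C)c(O)cc1OCOCC[Si](C)(C)C | intermediate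
6 | 4-(methoxymethoxy)-5-(2-methylbut-3-en-2-yl)-2-{[2-(trimethylsilyl)ethoxy]methoxy}benzaldehyde | O=Cc1cc(C(C)(C)C=C)c(OCOC)cc1OCOCC[Si](C)(C)C | intermediate
7 | 2-bromo-4,5-dihydroxybenzaldehyde | O=Cc1cc(O)c(O)cc1Br | starting material
8 | 4-(allyloxy)-2-bromo-5-hydroxybenzaldehyde | O=Cc1cc(O)c(OCC=C)cc1Br | intermediate
9 | 4-(allyloxy)-2-bromo-5-(methoxymethoxy)benzaldehyde | O=Cc1cc(OCOC)c(OCC=C)cc1Br | intermediate
10 | 1-[4-(allyloxy)-2-bromo-5-(methoxymethoxy)phenyl]ethan-1-ol (racemic) | CC(O)c1cc(OCOC)c(OCC=C)cc1Br | intermediate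
11 | lithium 1-[4-(allyloxy)-2-lithio-5-(methoxymethoxy)phenyl]ethan-1-olate (not isolated) | [Li]OC(C)c1cc(OCOC)c(OCC=C)cc1[Li] | intermediate
12 | 1-[4-(allyloxy)-5-(methoxymethoxy)-2-(3-methylbut-2-en-1-yl)phenyl]ethan-1-ol (racemic) | CC(O)c1cc(OCOC)c(OCC=C)cc1CC=C(C)C | intermediate
13 | 1-[4-(allyloxy)-5-(methoxymethoxy)-2-(3-methylbut-2-en-1-yl)phenyl]ethan-1-one | CC(=O)c1cc(OCOC)c(OCC=C)cc1CC=C(C)C | intermediate
14 | (E)-1-[4-(allyloxy)-5-(methoxymethoxy)-2-(3-methylbut-2-en-1-yl)phenyl]-3-[4-(methoxymethoxy)-5-(2-methylbut-3-en-2-yl)-2-{[2-(trimethylsilyl)ethoxy]methoxy}phenyl]prop-2-en-1-one | O=C(/C=C/c1cc(C(C)(C)C=C)c(OCOC)cc1OCOCC[Si](C)(C)C)c1cc(OCOC)c(OCC=C)cc1CC=C(C)C | intermediate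
15 | 1-[4-(allyloxy)-5-(methoxymethoxy)-2-(3-methylbut-2-en-1-yl)phenyl]-3-[4-(methoxymethoxy)-5-(2-methylbut-3-en-2-yl)-2-{[2-(trimethylsilyl)ethoxy]methoxy}phenyl]propan-1-one | O=C(CCc1cc(C(C)(C)C=C)c(OCOC)cc1OCOCC[Si](C)(C)C)c1cc(OCOC)c(OCC=C)cc1CC=C(C)C | intermediate
16 | (1R)-1-[4-(allyloxy)-5-(methoxymethoxy)-2-(3-methylbut-2-en-1-yl)phenyl]-3-[4-(methoxymethoxy)-5-(2-methylbut-3-en-2-yl)-2-{[2-(trimethylsilyl)ethoxy]methoxy}phenyl]propan-1-ol | O[C@H](CCc1cc(C(C)(C)C=C)c(OCOC)cc1OCOCC[Si](C)(C)C)c1cc(OCOC)c(OCC=C)cc1CC=C(C)C | intermediate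
17 | (1R)-1-[4-(allyloxy)-5-(methoxymethoxy)-2-(3-methylbut-2-en-1-yl)phenyl]-3-[2-hydroxy-4-(methoxymethoxy)-5-(2-methylbut-3-en-2-yl)phenyl]propan-1-ol | O[C@H](CCc1cc(C(C)(C)C=C)c(OCOC)cc1O)c1cc(OCOC)c(OCC=C)cc1CC=C(C)C | intermediate
18 | (2S)-2-[4-(allyloxy)-5-(methoxymethoxy)-2-(3-methylbut-2-en-1-yl)phenyl]-7-(methoxymethoxy)-6-(2-methylbut-3-en-2-yl)chromane | C=CC(C)(C)c1cc2c(cc1OCOC)O[C@H](c1cc(OCOC)c(OCC=C)cc1CC=C(C)C)CC2 | intermediate
19 | 2-(methoxymethoxy)-4-[(2S)-7-(methoxymethoxy)-6-(2-methylbut-3-en-2-yl)chroman-2-yl]-5-(3-methylbut-2-en-1-yl)phenol | C=CC(C)(C)c1cc2c(cc1OCOC)O[C@H](c1cc(OCOC)c(O)cc1CC=C(C)C)CC2 | intermediate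
20 | 3-methylbut-2-enal (prenal) | CC(C)=CC=O | starting material
21 | (2S)-7-(methoxymethoxy)-2-[8-(methoxymethoxy)-4-(2-methylprop-1-en-1-yl)-5-(3-methylbut-2-en-1-yl)-2-phenyl-4H-1,3,2-benzodioxaborin-6-yl]-6-(2-methylbut-3-en-2-yl)chromane (epimers at the borinane C-4, not isolated) | C=CC(C)(C)c1cc2c(cc1OCOC)O[C@H](c1cc(OCOC)c3OB(c4ccccc4)OC(C=C(C)C)c3c1CC=C(C)C)CC2 | intermediate
22 | 2-(methoxymethoxy)-4-[(2S)-7-(methoxymethoxy)-6-(2-methylbut-3-en-2-yl)chroman-2-yl]-5-(3-methylbut-2-en-1-yl)-6-(3-methylbut-2-en-1-ylidene)cyclohexa-2,4-dien-1-one (not isolated) | C=CC(C)(C)c1cc2c(cc1OCOC)O[C@H](C1=C(CC=C(C)C)C(=CC=C(C)C)C(=O)C(OCOC)=C1)CC2 | intermediate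
23 | (2S)-7-(methoxymethoxy)-2-[8-(methoxymethoxy)-2,2-dimethyl-5-(3-methylbut-2-en-1-yl)-2H-chromen-6-yl]-6-(2-methylbut-3-en-2-yl)chromane | C=CC(C)(C)c1cc2c(cc1OCOC)O[C@H](c1cc(OCOC)c3c(c1CC=C(C)C)C=CC(C)(C)O3)CC2 | intermediate
24 | (2S)-2-[(3S,4S)-3,4-epoxy-8-(methoxymethoxy)-2,2-dimethyl-5-(3-methylbut-2-en-1-yl)chroman-6-yl]-7-(methoxymethoxy)-6-(2-methylbut-3-en-2-yl)chromane | C=CC(C)(C)c1cc2c(cc1OCOC)O[C@H](c1cc(OCOC)c3c(c1CC=C(C)C)[C@@H]1O[C@@H]1C(C)(C)O3)CC2 | intermediate
25 | (3S)-8-(methoxymethoxy)-6-[(2S)-7-(methoxymethoxy)-6-(2-methylbut-3-en-2-yl)chroman-2-yl]-2,2-dimethyl-5-(3-methylbut-2-en-1-yl)chroman-3-ol | C=CC(C)(C)c1cc2c(cc1OCOC)O[C@H](c1cc(OCOC)c3c(c1CC=C(C)C)C[C@H](O)C(C)(C)O3)CC2 | intermediate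
26 | (3S)-6-[(2S)-7-hydroxy-6-(2-methylbut-3-en-2-yl)chroman-2-yl]-2,2-dimethyl-5-(3-methylbut-2-en-1-yl)chromane-3,8-diol (CNP0323011.1) | C=CC(C)(C)c1cc2c(cc1O)O[C@H](c1cc(O)c3c(c1CC=C(C)C)C[C@H](O)C(C)(C)O3)CC2 | target

**Step count and risks**

Total step count: 19. Longest linear sequence: 15 steps (steps 5 to 19, from 7 to 26); the A-ring branch (steps 1 to 4) joins at step 10.

Steps most likely to fail:

Step 17. What may go wrong: oxygen transfer or hypochlorite chlorination at the prenyl or 1,1-dimethylallyl alkenes or on the electron-rich rings may compete with epoxidation of the chromene, and the peri prenyl group may lower the facial selectivity. The fallback sets out from 23 and comes back at 25, and it avoids an electrophilic oxidant altogether. A copper-catalysed enantioselective protoboration (CuCl, NaOt-Bu, a chiral bisphosphine of the DTBM-SEGPHOS type in the enantiomer that leads to (3''S), B2pin2, MeOH, THF), which acts only on aryl-conjugated alkenes, should add boron to C-3'' and hydrogen to benzylic C-4'' and give the C-3'' pinacol boronate F1. Oxidation of F1 with NaBO3 in THF–water, with retention at carbon, should then give 25 directly.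

Step 16. What may go wrong: C–C bond formation at the hindered C-3' beside the prenyl group may be slow, quinone methide 22 may be diverted by hydrogen shift or oligomerisation, MOM groups may be partly lost in hot acid, and the 4'-hydroxyflavan may open thermally and erode C-2. The fallback sets out from 19 and comes back at 23, and it makes the C–O bond first. O-Alkylation of 19 with 3-chloro-3-methylbut-1-yne (CuCl2 cat., DBU, MeCN, 0 °C) should give the aryl 1,1-dimethylpropargyl ether F2. Heating F2 in o-xylene at 140 °C should give 23 by propargyl Claisen rearrangement, 1,5-hydrogen shift and oxa-6π electrocyclisation; here the C–C bond forms intramolecularly and C-3' is the only open ortho position.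

Step 3. What may go wrong: the allyl unit may migrate to C-3 instead of C-5, the ortho-(1,1-dimethylallyl)phenol may rearrange further (abnormal Claisen), or the prenyl group may be lost by ether cleavage. The fallback sets out from 1 and comes back at 6, and it fixes the position by cross-coupling. Bromination of 1 (Br2, AcOH) should give 5-bromo-2,4-dihydroxybenzaldehyde F3. MOM protection of the non-chelated 4-OH (MOMCl, K2CO3, acetone) should give 5-bromo-2-hydroxy-4-(methoxymethoxy)benzaldehyde F4. A γ-selective Suzuki–Miyaura coupling of F4 with prenylboronic acid pinacol ester (Pd catalyst with a bulky biarylphosphine chosen for the branched product, K3PO4) should give 2-hydroxy-4-(methoxymethoxy)-5-(2-methylbut-3-en-2-yl)benzaldehyde F5. SEM protection of F5 (SEMCl, K2CO3, DMF) then gives 6.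

Further compounds
F1 | step 17 | 2-[(3S)-8-(methoxymethoxy)-6-[(2S)-7-(methoxymethoxy)-6-(2-methylbut-3-en-2-yl)chroman-2-yl]-2,2-dimethyl-5-(3-methylbut-2-en-1-yl)chroman-3-yl]-4,4,5,5-tetramethyl-1,3,2-dioxaborolane | C=CC(C)(C)c1cc2c(cc1OCOC)O[C@H](c1cc(OCOC)c3c(c1CC=C(C)C)C[C@H](B4OC(C)(C)C(C)(C)O4)C(C)(C)O3)CC2
F2 | step 16 | (2S)-7-(methoxymethoxy)-2-[5-(methoxymethoxy)-2-(3-methylbut-2-en-1-yl)-4-[(2-methylbut-3-yn-2-yl)oxy]phenyl]-6-(2-methylbut-3-en-2-yl)chromane | C=CC(C)(C)c1cc2c(cc1OCOC)O[C@H](c1cc(OCOC)c(OC(C)(C)C#C)cc1CC=C(C)C)CC2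
F3 | step 3 | 5-bromo-2,4-dihydroxybenzaldehyde | O=Cc1cc(Br)c(O)cc1O
F4 | step 3 | 5-bromo-2-hydroxy-4-(methoxymethoxy)benzaldehyde | O=Cc1cc(Br)c(OCOC)cc1O
F5 | step 3 | 2-hydroxy-4-(methoxymethoxy)-5-(2-methylbut-3-en-2-yl)benzaldehyde | O=Cc1cc(C(C)(C)C=C)c(OCOC)cc1O
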